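## Structural features

The target is a 2,3,4-trisubstituted oxolane. Ring atoms are numbered O1, C2, C3, C4, C5; C6 is the hydroxymethyl carbon on C3 and C7 the exocyclic carbinol carbon on C4. C2 carries the 3,4,5-trimethoxyphenyl ring, C7 carries OH and the 3,4-dimethoxyphenyl ring, and C5 is an unsubstituted OCH2. There are four contiguous stereocentres, C2 (R), C3 (S), C4 (R) and C7 (S); the three ring substituents are all-trans and C7 is 1,2-related to C4 outside the ring. The two aryl groups differ, so the pseudo-symmetric chain C2–C3–C4–C7 cannot be built by a dimerisation. C2–O1 and C7–OH are both benzylic to electron-rich rings and ionise easily (SN1 exchange, epimerisation, dehydration), the free carbinol more so than the ring ether. The 3,4-trans oxolane maps onto the cis-α,β-disubstituted series of the classical lignan butyrolactones, which lactone enolate chemistry does not deliver directly. The difficulty is therefore the unsymmetrical stereotetrad, not the ring as such. The key step exploits the unit O1–C5–C4–C7–O, an aldol pattern once C7 is an aldehyde: O1, C5, C7 and the C7 oxygen can be taken from one vicinal diol in which C5 is bonded to C7, and C5 is moved from C7 to C4 while C2–C3 is formed.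

## Logic of the disconnections

14 ⇒ 13. The O–Si bond on the C6 oxygen is cut. C6–OH must be masked from step 3 to step 7. This costs one protecting group and demands a fluoride cleavage that leaves both benzylic C–O bonds alone.

13 ⇒ 12. The C7–H bond is cut (carbinol to aryl ketone). C7 is the most labile stereocentre and the only one outside the ring, so it is set last by 1,2-induction from C4. The gain is that no earlier step has to respect C7. The demand is a Felkin-selective hydride addition.

12 ⇒ 11 ⇒ 9 + 10. The C7–aryl bond is cut. The whole dimethoxyphenyl ring arrives as a nucleophile on an aldehyde. The addition need not be selective, because C7 of 11 is erased on the way to 12. The demand is that 1,2-addition outruns enolisation at C4.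

9 ⇒ 6 (key). C2–C3 and C4–C5 are cut, C5 is rejoined to C7, and C2 is rejoined to the C7 oxygen. The oxolane with three contiguous stereocentres becomes a 1,3-dioxolane acetal with one stereocentre (the future C7) and an E-alkene (future C3=C4). The forward step must form two C–C bonds, move C5 from C7 to C4, and pass the chirality of a centre that it destroys on to C2 and C3.

6 ⇒ 5 + 2. The C3=C4 double bond is cut by cross-metathesis. This separates the C3/C6 unit from the chiral C4/C5/C7 unit. The demand is E geometry, which becomes the 2,3-trans relation.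

5 ⇒ 3 + 4, and 2 ⇒ 1. The two acetal C–O bonds and the Si–O bond are cut. This reaches a C4 chiral-pool diol, an aryl aldehyde and allyl alcohol. The acetal carbon configuration is irrelevant because it becomes sp2 in the key step.

## Other disconnections considered

Alternative 1: the lignan lactone logic, which comes to mind first. Cut O1–C2 and C2–C3. The enolate of a β-substituted γ-butyrolactone (carbonyl = C6, OCH2 = C5, β-substituent = silylated C7 carbinol) would add to 4 to give lactone A1. LiAlH4 would give triol A2, and acid would close O1–C2 by 5-exo attack of the C5 hydroxyl on the C2 benzylic cation. Grounds against: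
- The required A1 is the cis-α,β-lactone. Enolate aldol anti to the β-substituent gives the trans lactone and hence the 3,4-cis oxolane, so an epimerisation against the thermodynamic bias would be needed.
- In A2 two electron-rich benzylic C–O bonds (C2, C7) and two primary hydroxyls compete in the SN1 closure. Both the constitution and the C7 configuration are at stake.
- The lactone needs its own multi-step asymmetric synthesis and more protecting groups.

Alternative 2: [1,3] O-to-C ring contraction of a seven-membered vinyl acetal. Cut only C2–C3 and join C2 to the oxygen of a C6 enol. The 4,5-dihydro-1,3-dioxepine A3 would ionise with a Lewis acid to an oxocarbenium/enolate pair and re-close to the oxolane-3-carbaldehyde A4; NaBH4 and desilylation would finish. This is the nearest relative of the chosen plan, and C4 would be a retained carbon stereocentre. Grounds against: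
- A3 must already hold the C4/C7 pair in a 5-substituted cyclic enol acetal. The direct entries (Heck-type arylation or double-bond isomerisation of 4,7-dihydro-1,3-dioxepines) neither install a hydroxybenzyl group nor fix the position of the enol ether.
- The silylated C7–O bond, benzylic to the dimethoxyphenyl ring, would have to survive the Lewis acid that ionises the acetal.
- More steps are needed to reach a less certain precursor.

Alternative 3: [3+2] cycloaddition of a carbonyl ylide. Cut C2–C3 and C4–C5, the same pair as in the chosen plan, but between two molecules. The non-stabilised ylide A5 from the trimethoxybenzaldehyde would add to the (E)-aroylacrylate A6 to give keto ester A7, with 3,4-trans from the alkene geometry. Grounds against: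
- A6 has two acceptor groups of similar strength, so nothing dictates which ylide terminus bonds to which alkene carbon.
- Exo/endo control of C2 is weak for non-stabilised ylides, and the adduct would be racemic.
- Ester and ketone would then need differentiation.
The chosen plan makes the same two bonds within one molecule, where the tether fixes the regiochemistry and one purchased stereocentre fixes the absolute configuration.

Key step: step 4

Remark: the ring locants of the target (O1, C2–C5, C6, C7 as defined above) are kept in the names of all oxolane intermediates. Compound 3 and the THF solution of 10 are taken as commercial.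

## Route

Step 1
Reactants: 1 prop-2-en-1-ol (allyl alcohol)
Product: 2 tert-butyl(diphenyl)(prop-2-en-1-yloxy)silane
Conditions: TBDPSCl (1.05 equiv), imidazole (1.5 equiv), CH2Cl2, 0 °C → rt
Reagents that add atoms: tert-butyl(chloro)diphenylsilane (TBDPSCl), CC(C)(C)[Si](Cl)(c1ccccc1)c1ccccc1
Why: Standard imidazole-mediated silylation of a primary alcohol; no stereocentre is involved, and the TBDPS group is chosen to survive the Lewis acid of step 4.

Step 2
Reactants: 3 (2S)-but-3-ene-1,2-diol; 4 3,4,5-trimethoxybenzaldehyde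
Product: 5 (4S)-4-ethenyl-2-(3,4,5-trimethoxyphenyl)-1,3-dioxolane (both C2 epimers)
Conditions: PPTS (5 mol %), PhH, reflux, Dean–Stark
Reagents that add atoms: none
Why: Acid-catalysed acetalisation of a 1,2-diol with azeotropic removal of water; the stereocentre of 3 is not touched, and the acetal epimer mixture is irrelevant because that carbon becomes sp2 in step 4.

Step 3
Reactants: 5 (4S)-4-ethenyl-2-(3,4,5-trimethoxyphenyl)-1,3-dioxolane; 2 tert-butyl(diphenyl)(prop-2-en-1-yloxy)silane (3 equiv)
Product: 6 tert-butyl(diphenyl)silyl ether of (2E)-3-[(4S)-2-(3,4,5-trimethoxyphenyl)-1,3-dioxolan-4-yl]prop-2-en-1-ol (both acetal epimers)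
Conditions: Hoveyda–Grubbs II (5 mol %), CH2Cl2, 40 °C
Reagents that add atoms: none
Why: Olefin cross-metathesis of an allylic-oxygenated vinyl group with an excess of a simple allyl ether; secondary metathesis should favour the E isomer, and the stereocentre is not part of the reacting bond.

Step 4
Reactants: 6 tert-butyl(diphenyl)silyl ether of (2E)-3-[(4S)-2-(3,4,5-trimethoxyphenyl)-1,3-dioxolan-4-yl]prop-2-en-1-ol
Product: 9 (2R,3S,4R)-3-{[tert-butyl(diphenyl)silyl]oxymethyl}-2-(3,4,5-trimethoxyphenyl)oxolane-4-carbaldehyde, via ring-opened oxocarbenium stannate 7 (not isolated), via methyleneoxonium tin enolate 8 (not isolated)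
Conditions: SnCl4 (1.5 equiv), CH2Cl2, –78 → –20 °C; Et3N, then aq NaHCO3
Reagents that add atoms: none
Why: SnCl4 opens the acetal at the allylic oxygen (opening at the primary oxygen is reversible and unproductive) to the (E)-aryl oxocarbenium 7, a 2-oxonia-1,5-diene. A chair 2-oxonia-Cope shift, accelerated by the stannyloxy group on the sp3 carbon, forms C2–C3 and cuts C5–C7 to give 8, which collapses by aldol addition (C4–C5) and releases SnCl4; a Prins cyclisation followed by pinacol shift of C5 would form the same bonds through the same chair. The closest known reaction type is the Lewis acid rearrangement of 4-alkenyl-1,3-dioxolanes to 3-acyl oxolanes (Prins–pinacol or oxonia-Cope–aldol), the oxygen counterpart of the aza-Cope–Mannich reaction. The oxolane closes at C4–C5 in the 5-(enolexo)-endo-trig mode, the enolate carbon attacking the O1=C5 oxocarbenium that lies inside the new ring. C2 and C3 are set together in the chair: the E-oxocarbenium puts the aryl group equatorial and the E-alkene puts CH2OSi equatorial, hence 2,3-trans, and the S carbinol carbon selects the chair in which its bulky O–SnCl4 group is equatorial, hence 2R,3S. C4 is set in the aldol closure with the formyl group trans to the C3 substituent; it is α to the aldehyde, so any cis isomer can equilibrate through the enol to all-trans 9. The step needs transfer of chirality from a centre that it destroys; this rests on the equatorial preference of the stannyloxy group and on the E geometry of both π bonds, while the tether fixes the regiochemistry.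

Step 5
Reactants: 9 (2R,3S,4R)-3-{[tert-butyl(diphenyl)silyl]oxymethyl}-2-(3,4,5-trimethoxyphenyl)oxolane-4-carbaldehyde; 10 (3,4-dimethoxyphenyl)magnesium bromide (0.5 M in THF, 1.5 equiv)
Product: 11 (3,4-dimethoxyphenyl)[(2R,3S,4R)-3-{[tert-butyl(diphenyl)silyl]oxymethyl}-2-(3,4,5-trimethoxyphenyl)oxolan-4-yl]methanol (both C7 epimers)
Conditions: THF, –78 °C; then H2O
Reagents that add atoms: none
Why: Grignard 1,2-addition to an aldehyde, which should be faster than enolisation at –78 °C. C7 needs no control here because it is erased in step 6; Felkin–Anh attack is expected to favour the 7R epimer, which is why C7 is set by reduction instead.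

Step 6
Reactants: 11 (3,4-dimethoxyphenyl)[(2R,3S,4R)-3-{[tert-butyl(diphenyl)silyl]oxymethyl}-2-(3,4,5-trimethoxyphenyl)oxolan-4-yl]methanol
Product: 12 (3,4-dimethoxyphenyl)[(2R,3S,4R)-3-{[tert-butyl(diphenyl)silyl]oxymethyl}-2-(3,4,5-trimethoxyphenyl)oxolan-4-yl]methanone
Conditions: Dess–Martin periodinane (1.3 equiv), CH2Cl2, 0 °C → rt
Reagents that add atoms: none
Why: Dess–Martin oxidation of a secondary benzylic alcohol under near-neutral conditions; C4, now α to the ketone, already has the thermodynamically preferred trans arrangement.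

Step 7
Reactants: 12 (3,4-dimethoxyphenyl)[(2R,3S,4R)-3-{[tert-butyl(diphenyl)silyl]oxymethyl}-2-(3,4,5-trimethoxyphenyl)oxolan-4-yl]methanone
Product: 13 (S)-(3,4-dimethoxyphenyl)[(2R,3S,4R)-3-{[tert-butyl(diphenyl)silyl]oxymethyl}-2-(3,4,5-trimethoxyphenyl)oxolan-4-yl]methanol
Conditions: L-Selectride (1.3 equiv), THF, –78 °C; then H2O
Reagents that add atoms: none
Why: Felkin–Anh reduction by a bulky hydride: the branched ring carbon C3 stands anti to the incoming hydride and C5 sits next to the carbonyl oxygen, which places the new OH anti to C5 in the Ar–C7–C4–C3 zigzag, that is 7S. A chelate between the ketone oxygen and O1 would expose the same face.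

Step 8
Reactants: 13 (S)-(3,4-dimethoxyphenyl)[(2R,3S,4R)-3-{[tert-butyl(diphenyl)silyl]oxymethyl}-2-(3,4,5-trimethoxyphenyl)oxolan-4-yl]methanol
Product: 14 [(2R,3S,4R)-4-[(S)-(3,4-dimethoxyphenyl)(hydroxy)methyl]-2-(3,4,5-trimethoxyphenyl)oxolan-3-yl]methanol (target, CNP0172668.1)
Conditions: TBAF (1.2 equiv), THF, 0 °C → rt
Reagents that add atoms: none
Why: Fluoride-induced desilylation driven by the Si–F bond; the conditions are non-acidic, so both benzylic C–O bonds and all four stereocentres should stay intact.

## Compound list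

1 | prop-2-en-1-ol | C=CCO | starting material
2 | tert-butyl(diphenyl)(prop-2-en-1-yloxy)silane | C=CCO[Si](c1ccccc1)(c1ccccc1)C(C)(C)C | intermediate
3 | (2S)-but-3-ene-1,2-diol | C=C[C@H](O)CO | starting material
4 | 3,4,5-trimethoxybenzaldehyde | COc1cc(C=O)cc(OC)c1OC | starting material
5 | (4S)-4-ethenyl-2-(3,4,5-trimethoxyphenyl)-1,3-dioxolane, both C2 epimers | C=C[C@H]1COC(c2cc(OC)c(OC)c(OC)c2)O1 | intermediate
6 | tert-butyl(diphenyl)silyl ether of (2E)-3-[(4S)-2-(3,4,5-trimethoxyphenyl)-1,3-dioxolan-4-yl]prop-2-en-1-ol, both acetal epimers | CC(C)(C)[Si](OC/C=C/[C@H]1COC(c2cc(OC)c(OC)c(OC)c2)O1)(c1ccccc1)c1ccccc1 | intermediate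
7 | zwitterion: (E)-oxocarbenium of 3,4,5-trimethoxybenzaldehyde O-alkylated by the (2S,3E)-5-silyloxy-2-(tetrachlorostannyloxy)pent-3-enyl chain | CC(C)(C)[Si](OC/C=C/[C@@H](C/[O+]=C/c1cc(OC)c(OC)c(OC)c1)O[Sn-](Cl)(Cl)(Cl)Cl)(c1ccccc1)c1ccccc1 | intermediate (not isolated)
8 | zwitterion: methyleneoxonium on the benzylic oxygen and (E)-tin(IV) enolate of the C4–C7 aldehyde, C2 (R) and C3 (S) set | C=[O+][C@@H](c1cc(OC)c(OC)c(OC)c1)[C@H](CO[Si](c1ccccc1)(c1ccccc1)C(C)(C)C)/C=C/O[Sn-](Cl)(Cl)(Cl)Cl | intermediate (not isolated)
9 | (2R,3S,4R)-3-{[tert-butyl(diphenyl)silyl]oxymethyl}-2-(3,4,5-trimethoxyphenyl)oxolane-4-carbaldehyde | O=C[C@H]1CO[C@@H](c2cc(OC)c(OC)c(OC)c2)[C@@H]1CO[Si](c1ccccc1)(c1ccccc1)C(C)(C)C | intermediate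
10 | (3,4-dimethoxyphenyl)magnesium bromide | COc1ccc([Mg]Br)cc1OC | starting material
11 | (3,4-dimethoxyphenyl)[(2R,3S,4R)-3-{[tert-butyl(diphenyl)silyl]oxymethyl}-2-(3,4,5-trimethoxyphenyl)oxolan-4-yl]methanol, both C7 epimers | COc1ccc(C(O)[C@H]2CO[C@@H](c3cc(OC)c(OC)c(OC)c3)[C@@H]2CO[Si](c4ccccc4)(c4ccccc4)C(C)(C)C)cc1OC | intermediate
12 | (3,4-dimethoxyphenyl)[(2R,3S,4R)-3-{[tert-butyl(diphenyl)silyl]oxymethyl}-2-(3,4,5-trimethoxyphenyl)oxolan-4-yl]methanone | COc1ccc(C(=O)[C@H]2CO[C@@H](c3cc(OC)c(OC)c(OC)c3)[C@@H]2CO[Si](c4ccccc4)(c4ccccc4)C(C)(C)C)cc1OC | intermediate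
13 | (S)-(3,4-dimethoxyphenyl)[(2R,3S,4R)-3-{[tert-butyl(diphenyl)silyl]oxymethyl}-2-(3,4,5-trimethoxyphenyl)oxolan-4-yl]methanol | COc1ccc([C@@H](O)[C@H]2CO[C@@H](c3cc(OC)c(OC)c(OC)c3)[C@@H]2CO[Si](c4ccccc4)(c4ccccc4)C(C)(C)C)cc1OC | intermediate
14 | [(2R,3S,4R)-4-[(S)-(3,4-dimethoxyphenyl)(hydroxy)methyl]-2-(3,4,5-trimethoxyphenyl)oxolan-3-yl]methanol | COc1ccc([C@@H](O)[C@H]2CO[C@@H](c3cc(OC)c(OC)c(OC)c3)[C@@H]2CO)cc1OC | target

## Step count and least certain steps

Total step count: 8. Longest linear sequence: 7 steps (steps 2–8, from 3 or 4); step 1 is a one-step branch.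

Step 4 (key step). The most likely failure is loss of stereochemical fidelity. The only stereocentre of 6 is destroyed, so any share of the chair that carries the stannyloxy group axial leads to the enantiomeric C2/C3 pair and erodes enantiopurity. A second danger is unproductive ionisation of the allylic C–O bonds (allylic acetal oxygen or allylic silyl ether), which would cause decomposition. A third is a 1,2-hydride shift in a stepwise Prins pathway in place of the C5 shift.

The fallback sets out from 4 and comes back at 11, using auxiliary control and a γ-aryl lactone: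
- (4R)-4-Benzyl-1,3-oxazolidin-2-one is N-acylated (n-BuLi, methyl 4-chloro-4-oxobutanoate) to the succinyl imide F1.
- Its dibutylboron enolate (Bu2BOTf, i-Pr2NEt, CH2Cl2, –78 °C) adds to 4 in an Evans syn aldol reaction to give the adduct F2.
- F2 lactonises onto its methyl ester to the trans lactone imide F3, in which C2 and C3 have the target configuration.
- NaBH4 in THF/H2O removes the auxiliary reductively to the hydroxymethyl lactone F4, and TBDPSCl/imidazole gives the silyl ether F5.
- The lithium enolate of F5 (LDA, THF, –78 °C) adds to 3,4-dimethoxybenzaldehyde anti to the C3 substituent to give the aldol F6. This sets C4; both C7 epimers are usable.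
- LiAlH4 opens the lactone to the triol F7.
- TsCl/pyridine sulfonylates the primary hydroxyl to the tosylate F8, and the C2 hydroxyl closes the ring by 5-exo-tet displacement to 11, which rejoins the route at step 6.

Step 3. Poor E/Z selectivity and homodimerisation of either partner are the likely problems. A Z-alkene would enter the chair of step 4 with an axial CH2OSi group and lead into the 2,3-cis series. The fallback sets out from 5 and comes back at 6, fixing the geometry by olefination:
- Lemieux–Johnson cleavage of the vinyl group (OsO4 cat., NaIO4, 2,6-lutidine, dioxane/H2O) gives the aldehyde F9.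
- Horner–Wadsworth–Emmons reaction with triethyl phosphonoacetate (NaH, THF, 0 °C) gives the (E)-enoate F10.
- DIBAL-H (CH2Cl2, –78 °C) gives the allylic alcohol F11, and TBDPSCl/imidazole gives 6.

Step 7. Poor facial selectivity is possible, because the two ring carbons on C4 (C3 and C5) may not differ enough for clean Felkin control. The fallback sets out from 12 and comes back at 13. It moves stereocontrol from the substrate to a catalyst: Corey–Bakshi–Shibata reduction with the (R)-2-methyl oxazaborolidine and BH3·SMe2, whose sense (aryl as the large group) coincides with the Felkin preference. It makes no new compound.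

Step 5. The basic Grignard reagent may enolise the α-branched β-alkoxy aldehyde, with C4 epimerisation or β-elimination of O1 (ring opening). The fallback sets out from 9 and comes back at 11. It replaces the organomagnesium addition by a Rh(I)-catalysed 1,2-addition of 3,4-dimethoxyphenylboronic acid in aqueous dioxane, a near-neutral transmetalation pathway. It makes no new compound.

## Further compounds

F1 | step 4 | (4R)-4-benzyl-3-(4-methoxy-4-oxobutanoyl)-1,3-oxazolidin-2-one | COC(=O)CCC(=O)N1[C@H](Cc2ccccc2)COC1=O
F2 | step 4 | methyl (3R,4R)-3-{[(4R)-4-benzyl-2-oxo-1,3-oxazolidin-3-yl]carbonyl}-4-hydroxy-4-(3,4,5-trimethoxyphenyl)butanoate | COC(=O)C[C@@H](C(=O)N1[C@H](Cc2ccccc2)COC1=O)[C@H](c1cc(OC)c(OC)c(OC)c1)O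
F3 | step 4 | (4R)-4-benzyl-3-{[(2R,3R)-5-oxo-2-(3,4,5-trimethoxyphenyl)oxolan-3-yl]carbonyl}-1,3-oxazolidin-2-one | O=C1C[C@@H](C(=O)N2[C@H](Cc3ccccc3)COC2=O)[C@H](c2cc(OC)c(OC)c(OC)c2)O1
F4 | step 4 | (4S,5R)-4-(hydroxymethyl)-5-(3,4,5-trimethoxyphenyl)oxolan-2-one | O=C1C[C@@H](CO)[C@H](c2cc(OC)c(OC)c(OC)c2)O1
F5 | step 4 | (4S,5R)-4-{[tert-butyl(diphenyl)silyl]oxymethyl}-5-(3,4,5-trimethoxyphenyl)oxolan-2-one | O=C1C[C@@H](CO[Si](c2ccccc2)(c2ccccc2)C(C)(C)C)[C@H](c2cc(OC)c(OC)c(OC)c2)O1
F6 | step 4 | (3S,4S,5R)-4-{[tert-butyl(diphenyl)silyl]oxymethyl}-3-[(3,4-dimethoxyphenyl)(hydroxy)methyl]-5-(3,4,5-trimethoxyphenyl)oxolan-2-one, both carbinol epimers | O=C1[C@H](C(O)c2ccc(OC)c(OC)c2)[C@@H](CO[Si](c2ccccc2)(c2ccccc2)C(C)(C)C)[C@H](c2cc(OC)c(OC)c(OC)c2)O1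
F7 | step 4 | (2R,3S,4R)-3-{[tert-butyl(diphenyl)silyl]oxymethyl}-2-[(3,4-dimethoxyphenyl)(hydroxy)methyl]-4-(3,4,5-trimethoxyphenyl)butane-1,4-diol, both carbinol epimers | OC[C@H](C(O)c1ccc(OC)c(OC)c1)[C@@H](CO[Si](c1ccccc1)(c1ccccc1)C(C)(C)C)[C@H](c1cc(OC)c(OC)c(OC)c1)O
F8 | step 4 | 1-O-(4-methylbenzenesulfonyl) derivative of F7 | Cc1ccc(S(=O)(=O)OC[C@H](C(O)c2ccc(OC)c(OC)c2)[C@@H](CO[Si](c2ccccc2)(c2ccccc2)C(C)(C)C)[C@H](c2cc(OC)c(OC)c(OC)c2)O)cc1
F9 | step 3 | (4R)-2-(3,4,5-trimethoxyphenyl)-1,3-dioxolane-4-carbaldehyde, both acetal epimers | O=C[C@H]1COC(c2cc(OC)c(OC)c(OC)c2)O1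
F10 | step 3 | ethyl (2E)-3-[(4S)-2-(3,4,5-trimethoxyphenyl)-1,3-dioxolan-4-yl]prop-2-enoate | CCOC(=O)/C=C/[C@H]1COC(c2cc(OC)c(OC)c(OC)c2)O1
F11 | step 3 | (2E)-3-[(4S)-2-(3,4,5-trimethoxyphenyl)-1,3-dioxolan-4-yl]prop-2-en-1-ol | OC/C=C/[C@H]1COC(c2cc(OC)c(OC)c(OC)c2)O1
F0 | step 7 | none | none
F0 | step 5 | none | none
A1 | alternative 1 | 4-[(S)-(tert-butyldimethylsilyloxy)(3,4-dimethoxyphenyl)methyl]-3-[hydroxy(3,4,5-trimethoxyphenyl)methyl]oxolan-2-one, 3,4-cis, ring centres configured as C3/C4 of the target | O=C1OC[C@H]([C@H](O[Si](C)(C)C(C)(C)C)c2ccc(OC)c(OC)c2)[C@@H]1C(O)c1cc(OC)c(OC)c(OC)c1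
A2 | alternative 1 | 2-[(S)-(tert-butyldimethylsilyloxy)(3,4-dimethoxyphenyl)methyl]-3-[hydroxy(3,4,5-trimethoxyphenyl)methyl]butane-1,4-diol, backbone centres configured as C4/C3 of the target | COc1ccc([C@@H](O[Si](C)(C)C(C)(C)C)[C@@H](CO)[C@@H](CO)C(O)c2cc(OC)c(OC)c(OC)c2)cc1OC
A3 | alternative 2 | (5R)-5-[(S)-(tert-butyldimethylsilyloxy)(3,4-dimethoxyphenyl)methyl]-2-(3,4,5-trimethoxyphenyl)-4,5-dihydro-1,3-dioxepine | COc1ccc([C@@H](O[Si](C)(C)C(C)(C)C)[C@H]2COC(c3cc(OC)c(OC)c(OC)c3)OC=C2)cc1OC
A4 | alternative 2 | (2R,3R,4R)-4-[(S)-(tert-butyldimethylsilyloxy)(3,4-dimethoxyphenyl)methyl]-2-(3,4,5-trimethoxyphenyl)oxolane-3-carbaldehyde | COc1ccc([C@@H](O[Si](C)(C)C(C)(C)C)[C@H]2CO[C@@H](c3cc(OC)c(OC)c(OC)c3)[C@@H]2C=O)cc1OC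
A5 | alternative 3 | carbonyl ylide of 3,4,5-trimethoxybenzaldehyde and a methylene unit | [CH2-][O+]=Cc1cc(OC)c(OC)c(OC)c1
A6 | alternative 3 | methyl (2E)-4-(3,4-dimethoxyphenyl)-4-oxobut-2-enoate | COC(=O)/C=C/C(=O)c1ccc(OC)c(OC)c1
A7 | alternative 3 | methyl (2R,3R,4R)-4-(3,4-dimethoxybenzoyl)-2-(3,4,5-trimethoxyphenyl)oxolane-3-carboxylate | COc1ccc(C(=O)[C@H]2CO[C@@H](c3cc(OC)c(OC)c(OC)c3)[C@@H]2C(=O)OC)cc1OC
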